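Retrosynthesis: after removal of three benzyl ethers, ring B is cut at three bonds (phenol numbering C1–C2, C3–C4 and C1–C6) into a 3-(2-arylethyl)cyclobutenone and a 1-methoxy-3-arylpropyne that already holds ring A and the bridge CH2.
Enabling feature: on ring B the bridge carbon C2 lies between C1–OH and C3–OMe, the arylethyl chain at C5 is para to it, and C4 and C6 are CH; this is the sequence that a vinylketene (C=O, CH, C-chain, CH2) and a methoxyalkyne (C–OMe, C–bridge) deliver.
The ynol ether is cut at its propargylic CH2–C(sp) bond into a ring A benzylic chloride and methoxyacetylide; ring A is methyl orsellinate, whose ester carbon becomes the bridge and whose C-methyl is extended to the bibenzyl arm by lateral lithiation.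
The cyclobutenone is cut by a ketene–alkyne (2+2) disconnection to a 4-arylbut-1-yne; this alkyne and the ring A arm both come from one benzylic bromide made from O-benzylvanillin.
Forward order: the two guaiacyl rings and ring A are bought, the arm is put on ring A, the four-membered ring is built on the other arm, ring B is formed last between the two halves, and hydrogenolysis ends the route.
Stereochemistry: the target has no stereocentre and no double-bond geometry; only regiochemistry matters, and it is fixed by the orsellinate pattern and by the polarity of the ketene–ynol ether cycloaddition.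

Key step: step 13

Step 1
Reactants: 1 4-benzyloxy-3-methoxybenzaldehyde (O-benzylvanillin)
Product: 2 (4-benzyloxy-3-methoxyphenyl)methanol
Conditions: NaBH4, MeOH–THF, 0 °C
Reagents that add atoms: none
Why: Hydride reduction of an aromatic aldehyde with NaBH4 is fast and chemoselective, and the aryl benzyl and methyl ethers are inert to it.

Step 2
Reactants: 2 (4-benzyloxy-3-methoxyphenyl)methanol
Product: 3 4-benzyloxy-3-methoxybenzyl bromide
Conditions: PBr3, Et2O, 0 °C
Reagents that add atoms: phosphorus tribromide, BrP(Br)Br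
Why: Bromination of a benzylic alcohol with PBr3 (nucleophilic substitution on the activated alcohol) is standard for alkoxybenzyl alcohols, and the short cold reaction spares the aryl ethers.

Step 3
Reactants: 3 4-benzyloxy-3-methoxybenzyl bromide; 4 1-trimethylsilylpropyne
Product: 6 [4-(4-benzyloxy-3-methoxyphenyl)but-1-yn-1-yl]trimethylsilane, via lithiated silylpropyne 5 (not isolated)
Conditions: n-BuLi, THF, −78 °C; then 3, −78 to 0 °C
Reagents that add atoms: none
Why: Deprotonation of 4 at its methyl group gives the silyl-capped propargyllithium 5, which is alkylated at its CH2 terminus by the reactive benzylic bromide (SN2 propargylation), the silyl group disfavouring the allenic product.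

Step 4
Reactants: 6 [4-(4-benzyloxy-3-methoxyphenyl)but-1-yn-1-yl]trimethylsilane
Product: 7 4-(4-benzyloxy-3-methoxyphenyl)but-1-yne
Conditions: K2CO3 (cat.), MeOH, rt
Reagents that add atoms: none
Why: Methanolysis of the C(sp)–Si bond with catalytic K2CO3 (protodesilylation of an alkynylsilane) frees the terminal alkyne without touching any other group.

Step 5
Reactants: 7 4-(4-benzyloxy-3-methoxyphenyl)but-1-yne; 8 trichloroacetyl chloride
Product: 10 4,4-dichloro-3-[2-(4-benzyloxy-3-methoxyphenyl)ethyl]cyclobut-2-en-1-one, via dichloroketene 9 (not isolated)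
Conditions: Zn(Cu), Et2O–DME, rt, slow addition of 8
Reagents that add atoms: none
Why: Dichloroketene 9, released from 8 by zinc, adds to terminal alkynes in a (2+2) cycloaddition with its carbonyl carbon bonding to the unsubstituted alkyne carbon, which gives the 3-substituted 4,4-dichlorocyclobutenone, while DME ties up ZnCl2 and the arenes and ethers are not attacked by the ketene.

Step 6
Reactants: 10 4,4-dichloro-3-[2-(4-benzyloxy-3-methoxyphenyl)ethyl]cyclobut-2-en-1-one
Product: 11 3-[2-(4-benzyloxy-3-methoxyphenyl)ethyl]cyclobut-2-en-1-one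
Conditions: Zn dust, AcOH, TMEDA, EtOH, 0 °C to rt
Reagents that add atoms: none
Why: Zinc in acetic acid buffered by TMEDA removes both α-chlorines (reductive dehalogenation of an α,α-dichloroketone) without reducing the strained enone or the benzyl ether.

Step 7
Reactants: 12 methyl orsellinate (methyl 2,4-dihydroxy-6-methylbenzoate)
Product: 13 methyl 2-hydroxy-4-methoxy-6-methylbenzoate
Conditions: MeI (1.05 equiv), K2CO3, acetone, rt
Reagents that add atoms: iodomethane, CI
Why: Williamson O-methylation with one equivalent of MeI takes place at the 4-hydroxyl, which is the more acidic one and is not held in the hydrogen bond to the ester carbonyl that deactivates the 2-hydroxyl.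

Step 8
Reactants: 13 methyl 2-hydroxy-4-methoxy-6-methylbenzoate
Product: 14 methyl 2-benzyloxy-4-methoxy-6-methylbenzoate
Conditions: BnBr, K2CO3, DMF, 60 °C
Reagents that add atoms: benzyl bromide, BrCc1ccccc1
Why: Williamson benzylation under more forcing conditions alkylates the remaining chelated phenol, the only nucleophilic site left.

Step 9
Reactants: 14 methyl 2-benzyloxy-4-methoxy-6-methylbenzoate; 3 4-benzyloxy-3-methoxybenzyl bromide
Product: 16 methyl 2-benzyloxy-6-[2-(4-benzyloxy-3-methoxyphenyl)ethyl]-4-methoxybenzoate, via benzylic lithio ester 15 (not isolated)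
Conditions: LiN(i-Pr)2 (1.05 equiv), THF, −78 °C; then 3, −78 to −40 °C
Reagents that add atoms: none
Why: The ester acidifies the ortho methyl group so that LiN(i-Pr)2 gives the benzylic anion 15 at −78 °C (lateral lithiation of an ortho-toluate), and its alkylation by bromide 3 builds the bibenzyl arm while the two ortho substituents shield the ester from self-condensation.

Step 10
Reactants: 16 methyl 2-benzyloxy-6-[2-(4-benzyloxy-3-methoxyphenyl)ethyl]-4-methoxybenzoate
Product: 17 {2-benzyloxy-6-[2-(4-benzyloxy-3-methoxyphenyl)ethyl]-4-methoxyphenyl}methanol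
Conditions: LiAlH4, THF, 0 °C to reflux; H2O/NaOH work-up
Reagents that add atoms: none
Why: LiAlH4 reduces even a doubly ortho-substituted aryl ester to the primary benzylic alcohol and leaves all ethers untouched.

Step 11
Reactants: 17 {2-benzyloxy-6-[2-(4-benzyloxy-3-methoxyphenyl)ethyl]-4-methoxyphenyl}methanol
Product: 19 1-benzyloxy-2-(chloromethyl)-3-[2-(4-benzyloxy-3-methoxyphenyl)ethyl]-5-methoxybenzene, via benzylic mesylate 18 (not isolated)
Conditions: MsCl, Et3N, CH2Cl2, −20 to 0 °C; cold aqueous wash, used crude at once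
Reagents that add atoms: methanesulfonyl chloride, CS(=O)(=O)Cl
Why: Mesylation of the electron-rich benzylic alcohol gives mesylate 18, which is displaced in the flask by chloride (nucleophilic substitution assisted by the ortho and para oxygen donors) in an amine-buffered medium free of acid, and the labile chloride is carried on without storage.

Step 12
Reactants: 19 1-benzyloxy-2-(chloromethyl)-3-[2-(4-benzyloxy-3-methoxyphenyl)ethyl]-5-methoxybenzene; 20 chloroacetaldehyde dimethyl acetal
Product: 22 1-benzyloxy-3-[2-(4-benzyloxy-3-methoxyphenyl)ethyl]-5-methoxy-2-(3-methoxyprop-2-yn-1-yl)benzene, via lithium methoxyacetylide 21 (not isolated)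
Conditions: 20, LiNEt2 (3 equiv, from Et2NH and n-BuLi), THF, 0 °C; then 19, DMPU, −78 to −20 °C; pH 7 phosphate buffer, cold
Reagents that add atoms: none
Why: Two eliminations and a deprotonation of acetal 20 by LiNEt2 give lithium methoxyacetylide 21, whose SN2 alkylation by the reactive benzylic chloride in THF/DMPU (alkylation of a metal alkoxyacetylide) should outpace attack by the neutral amine at low temperature, while the cold neutral quench guards against propargyl-to-allenyl isomerisation.

Step 13
Reactants: 11 3-[2-(4-benzyloxy-3-methoxyphenyl)ethyl]cyclobut-2-en-1-one; 22 1-benzyloxy-3-[2-(4-benzyloxy-3-methoxyphenyl)ethyl]-5-methoxy-2-(3-methoxyprop-2-yn-1-yl)benzene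
Product: 27 2-{2-benzyloxy-6-[2-(4-benzyloxy-3-methoxyphenyl)ethyl]-4-methoxybenzyl}-5-[2-(4-benzyloxy-3-methoxyphenyl)ethyl]-3-methoxyphenol, via vinylketene 23 (not isolated), via vinylcyclobutenone 24 (not isolated), via dienylketene 25 (not isolated), via cyclohexadienone 26 (not isolated)
Conditions: 11 (1.3 equiv), toluene, 80 °C then 110 °C; then KOH, MeOH, rt
Reagents that add atoms: none
Why: At 80 °C cyclobutenone 11 undergoes four-electron electrocyclic opening to vinylketene 23, whose carbonyl carbon is attacked by the benzyl-bearing carbon of ynol ether 22 in a (2+2) ketene–alkyne cycloaddition to give 4-vinylcyclobutenone 24; this opens again to dienylketene 25, which closes by six-electron electrocyclisation to cyclohexadienone 26 and tautomerises to the phenol. The closest known reaction type is the Danheiser benzannulation of 3-alkylcyclobutenones with 1-alkoxyalkynes, which gives 2,5-dialkylresorcinol monoethers; only the bulky ortho,ortho-disubstituted benzyl group on the alkyne lies outside the usual substrates. Ring B is closed by the thermally allowed disrotatory 6π electrocyclisation that joins the former carbonyl carbon to the former ring CH2 of 11, after the transient four-membered ring of 24 has been closed by the (2+2) step and opened again. No stereocentre is created in the product, since the sp3 carbons of 24 and 26 end up aromatic. The one selectivity required is the orientation of the cycloaddition, and the methoxy oxygen secures it by polarising the triple bond so that the remote carbon is the nucleophile; this places the bridge CH2 between the new OH (from the ketene carbonyl) and the OMe (from the alkyne) and para to the arylethyl chain. The methyl ynol ether has no retro-ene path, the benzyl ethers are inert to this neutral thermal cascade, and the closing KOH/MeOH treatment returns any phenol that was acylated by surplus ketene.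

Step 14
Reactants: 27 2-{2-benzyloxy-6-[2-(4-benzyloxy-3-methoxyphenyl)ethyl]-4-methoxybenzyl}-5-[2-(4-benzyloxy-3-methoxyphenyl)ethyl]-3-methoxyphenol
Product: 28 2-{2-hydroxy-6-[2-(4-hydroxy-3-methoxyphenyl)ethyl]-4-methoxybenzyl}-5-[2-(4-hydroxy-3-methoxyphenyl)ethyl]-3-methoxyphenol (CNP0079001.0)
Conditions: H2 (1 atm), Pd/C, EtOAc–MeOH, rt
Reagents that add atoms: none
Why: Hydrogenolysis of aryl benzyl ethers over Pd/C is the standard deprotection, and the molecule holds no other reducible group, the diarylmethane and bibenzyl C–C bonds being inert.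

Compound list
1 | 4-benzyloxy-3-methoxybenzaldehyde (O-benzylvanillin) | COc1cc(C=O)ccc1OCc1ccccc1 | starting material
2 | (4-benzyloxy-3-methoxyphenyl)methanol | COc1cc(CO)ccc1OCc1ccccc1 | intermediate
3 | 4-benzyloxy-3-methoxybenzyl bromide | COc1cc(CBr)ccc1OCc1ccccc1 | intermediate
4 | 1-trimethylsilylpropyne | CC#C[Si](C)(C)C | starting material
5 | 3-lithio-1-trimethylsilylpropyne (lithiated silylpropyne) | [Li]CC#C[Si](C)(C)C | intermediate
6 | [4-(4-benzyloxy-3-methoxyphenyl)but-1-yn-1-yl]trimethylsilane | COc1cc(CCC#C[Si](C)(C)C)ccc1OCc1ccccc1 | intermediate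
7 | 4-(4-benzyloxy-3-methoxyphenyl)but-1-yne | C#CCCc1ccc(OCc2ccccc2)c(OC)c1 | intermediate
8 | trichloroacetyl chloride | O=C(Cl)C(Cl)(Cl)Cl | starting material
9 | dichloroketene | O=C=C(Cl)Cl | intermediate
10 | 4,4-dichloro-3-[2-(4-benzyloxy-3-methoxyphenyl)ethyl]cyclobut-2-en-1-one | COc1cc(CCC2=CC(=O)C2(Cl)Cl)ccc1OCc1ccccc1 | intermediate
11 | 3-[2-(4-benzyloxy-3-methoxyphenyl)ethyl]cyclobut-2-en-1-one | COc1cc(CCC2=CC(=O)C2)ccc1OCc1ccccc1 | intermediate
12 | methyl orsellinate (methyl 2,4-dihydroxy-6-methylbenzoate) | COC(=O)c1c(C)cc(O)cc1O | starting material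
13 | methyl 2-hydroxy-4-methoxy-6-methylbenzoate | COC(=O)c1c(C)cc(OC)cc1O | intermediate
14 | methyl 2-benzyloxy-4-methoxy-6-methylbenzoate | COC(=O)c1c(C)cc(OC)cc1OCc1ccccc1 | intermediate
15 | methyl 2-benzyloxy-6-(lithiomethyl)-4-methoxybenzoate (benzylic lithio ester) | COC(=O)c1c(C[Li])cc(OC)cc1OCc1ccccc1 | intermediate
16 | methyl 2-benzyloxy-6-[2-(4-benzyloxy-3-methoxyphenyl)ethyl]-4-methoxybenzoate | COC(=O)c1c(CCc2ccc(OCc3ccccc3)c(OC)c2)cc(OC)cc1OCc1ccccc1 | intermediate
17 | {2-benzyloxy-6-[2-(4-benzyloxy-3-methoxyphenyl)ethyl]-4-methoxyphenyl}methanol | COc1cc(OCc2ccccc2)c(CO)c(CCc2ccc(OCc3ccccc3)c(OC)c2)c1 | intermediate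
18 | 2-benzyloxy-6-[2-(4-benzyloxy-3-methoxyphenyl)ethyl]-4-methoxybenzyl methanesulfonate (benzylic mesylate) | COc1cc(OCc2ccccc2)c(COS(C)(=O)=O)c(CCc2ccc(OCc3ccccc3)c(OC)c2)c1 | intermediate
19 | 1-benzyloxy-2-(chloromethyl)-3-[2-(4-benzyloxy-3-methoxyphenyl)ethyl]-5-methoxybenzene | COc1cc(OCc2ccccc2)c(CCl)c(CCc2ccc(OCc3ccccc3)c(OC)c2)c1 | intermediate
20 | chloroacetaldehyde dimethyl acetal (2-chloro-1,1-dimethoxyethane) | COC(CCl)OC | starting material
21 | lithium methoxyacetylide | [Li]C#COC | intermediate
22 | 1-benzyloxy-3-[2-(4-benzyloxy-3-methoxyphenyl)ethyl]-5-methoxy-2-(3-methoxyprop-2-yn-1-yl)benzene | COC#CCc1c(OCc2ccccc2)cc(OC)cc1CCc1ccc(OCc2ccccc2)c(OC)c1 | intermediate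
23 | 3-[2-(4-benzyloxy-3-methoxyphenyl)ethyl]buta-1,3-dien-1-one (vinylketene) | O=C=CC(=C)CCc1ccc(OCc2ccccc2)c(OC)c1 | intermediate
24 | racemic 2-{2-benzyloxy-6-[2-(4-benzyloxy-3-methoxyphenyl)ethyl]-4-methoxybenzyl}-4-[4-(4-benzyloxy-3-methoxyphenyl)but-1-en-2-yl]-3-methoxycyclobut-2-en-1-one (vinylcyclobutenone) | O=C1C(Cc2c(OCc3ccccc3)cc(OC)cc2CCc2ccc(OCc3ccccc3)c(OC)c2)=C(OC)C1C(=C)CCc1ccc(OCc2ccccc2)c(OC)c1 | intermediate
25 | (3E)-2-{2-benzyloxy-6-[2-(4-benzyloxy-3-methoxyphenyl)ethyl]-4-methoxybenzyl}-5-[2-(4-benzyloxy-3-methoxyphenyl)ethyl]-3-methoxyhexa-1,3,5-trien-1-one (dienylketene, ketene and vinyl groups cis on the enol ether double bond) | O=C=C(Cc1c(OCc2ccccc2)cc(OC)cc1CCc1ccc(OCc2ccccc2)c(OC)c1)/C(OC)=C\C(=C)CCc1ccc(OCc2ccccc2)c(OC)c1 | intermediate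
26 | 2-{2-benzyloxy-6-[2-(4-benzyloxy-3-methoxyphenyl)ethyl]-4-methoxybenzyl}-5-[2-(4-benzyloxy-3-methoxyphenyl)ethyl]-3-methoxycyclohexa-2,4-dien-1-one (cyclohexadienone) | O=C1CC(CCc2ccc(OCc3ccccc3)c(OC)c2)=CC(OC)=C1Cc1c(OCc2ccccc2)cc(OC)cc1CCc1ccc(OCc2ccccc2)c(OC)c1 | intermediate
27 | 2-{2-benzyloxy-6-[2-(4-benzyloxy-3-methoxyphenyl)ethyl]-4-methoxybenzyl}-5-[2-(4-benzyloxy-3-methoxyphenyl)ethyl]-3-methoxyphenol | COc1cc(OCc2ccccc2)c(Cc2c(O)cc(CCc3ccc(OCc4ccccc4)c(OC)c3)cc2OC)c(CCc2ccc(OCc3ccccc3)c(OC)c2)c1 | intermediate
28 | 2-{2-hydroxy-6-[2-(4-hydroxy-3-methoxyphenyl)ethyl]-4-methoxybenzyl}-5-[2-(4-hydroxy-3-methoxyphenyl)ethyl]-3-methoxyphenol (CNP0079001.0) | COc1cc(O)c(Cc2c(O)cc(CCc3ccc(O)c(OC)c3)cc2OC)c(CCc2ccc(O)c(OC)c2)c1 | target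

Total step count: 14 steps.
Longest linear sequence: 8 steps (steps 7 to 14 from methyl orsellinate; the sequences through steps 1 to 6 or through steps 1, 2 and 9 are equally long).

Steps most likely to fail

Step 12. The benzylic chloride may ionise and alkylate its own electron-rich rings, or be captured by diethylamine, before the acetylide reacts, and the product may isomerise to the allenyl ether while base is still present. The fallback sets out from alcohol 17 and lithium methoxyacetylide 21 (made from 20 as in step 12) and comes back at ynol ether 22, bypassing chloride 19. Quenching 21 with Bu3SnCl (THF, −78 °C to rt) should give the distillable, amine-free tributyl(methoxyethynyl)stannane F1. Alcohol 17 would be acylated with ClCO2Me and pyridine to the bench-stable benzylic methyl carbonate F2. Cross-coupling of F2 with F1 under zerovalent palladium catalysis (Pd2(dba)3, DPEphos, DMF, 60 °C) would proceed by oxidative addition into the benzylic C–O bond, loss of CO2 and transfer of the alkynyl group from tin, and should give 22 under neutral conditions with neither amine nor strong base present.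

Step 13. Capture of the vinylketene by the alkyne may be too slow next to the crowded ortho,ortho-disubstituted benzyl group, so that ketene dimerisation and thermal decay of the ynol ether take over. The fallback sets out from cyclobutenone 11, acetylide 21 and alcohol 17 and comes back at 27; the bond from the bridge carbon to ring B is then made by directed ortho-metalation instead of by annulation onto the hindered alkyne. Protonation of 21 (aqueous NH4Cl) and distillation would give methoxyacetylene F3, which is unhindered and should annulate with 11 in the same sense (toluene, 80 °C) to 5-[2-(4-benzyloxy-3-methoxyphenyl)ethyl]-3-methoxyphenol F4. MOMCl and i-Pr2NEt would convert it into the methoxymethyl ether F5. n-BuLi (THF, 0 °C) should lithiate F5 between its two oxygens to the 2-lithio derivative F6, which would add to the ring A aldehyde F7 (from 17 with MnO2, CH2Cl2) to give the racemic diarylmethanol F8. Ionic hydrogenation (Et3SiH, CF3CO2H, CH2Cl2, 0 °C) would remove the doubly benzylic hydroxyl and the methoxymethyl group in the same operation and give 27.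

Step 5. Oligomerisation of dichloroketene promoted by ZnCl2 and acid-induced decomposition of the strained chloro enone during reaction and purification may leave too little material for the long branch. The fallback sets out from alkyne 7 and comes back at cyclobutenone 11, bypassing 10 and step 6. N,N-dimethylacetamide, Tf2O and 2,4,6-collidine would give N,N-dimethylketeniminium triflate F9, whose (2+2) cycloaddition with 7 (1,2-dichloroethane, reflux) should give the cyclobuteniminium triflate F10 with the same orientation. Hydrolysis with aqueous NaHCO3 would then give 11 directly, without zinc or chlorinated intermediates.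

Further compounds
F1 | step 12 | tributyl(methoxyethynyl)stannane | CCCC[Sn](CCCC)(CCCC)C#COC
F2 | step 12 | 2-benzyloxy-6-[2-(4-benzyloxy-3-methoxyphenyl)ethyl]-4-methoxybenzyl methyl carbonate | COC(=O)OCc1c(OCc2ccccc2)cc(OC)cc1CCc1ccc(OCc2ccccc2)c(OC)c1
F3 | step 13 | methoxyacetylene | C#COC
F4 | step 13 | 5-[2-(4-benzyloxy-3-methoxyphenyl)ethyl]-3-methoxyphenol | COc1cc(O)cc(CCc2ccc(OCc3ccccc3)c(OC)c2)c1
F5 | step 13 | 1-[2-(4-benzyloxy-3-methoxyphenyl)ethyl]-3-methoxy-5-(methoxymethoxy)benzene | COCOc1cc(OC)cc(CCc2ccc(OCc3ccccc3)c(OC)c2)c1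
F6 | step 13 | {4-[2-(4-benzyloxy-3-methoxyphenyl)ethyl]-2-methoxy-6-(methoxymethoxy)phenyl}lithium | COCOc1cc(CCc2ccc(OCc3ccccc3)c(OC)c2)cc(OC)c1[Li]
F7 | step 13 | 2-benzyloxy-6-[2-(4-benzyloxy-3-methoxyphenyl)ethyl]-4-methoxybenzaldehyde | COc1cc(OCc2ccccc2)c(C=O)c(CCc2ccc(OCc3ccccc3)c(OC)c2)c1
F8 | step 13 | racemic {2-benzyloxy-6-[2-(4-benzyloxy-3-methoxyphenyl)ethyl]-4-methoxyphenyl}{4-[2-(4-benzyloxy-3-methoxyphenyl)ethyl]-2-methoxy-6-(methoxymethoxy)phenyl}methanol | COCOc1cc(CCc2ccc(OCc3ccccc3)c(OC)c2)cc(OC)c1C(O)c1c(OCc2ccccc2)cc(OC)cc1CCc1ccc(OCc2ccccc2)c(OC)c1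
F9 | step 5 | N,N-dimethylketeniminium triflate | C=C=[N+](C)C.[O-]S(=O)(=O)C(F)(F)F
F10 | step 5 | N,N-dimethyl-3-[2-(4-benzyloxy-3-methoxyphenyl)ethyl]cyclobut-2-en-1-iminium triflate | C[N+](C)=C1C=C(CCc2ccc(OCc3ccccc3)c(OC)c2)C1.[O-]S(=O)(=O)C(F)(F)F
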